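**Plan**

- Retrosynthesis: the ester C–O bond is cut first (aroyl chloride 21 plus the tertiary alkoxide of 11). In ring B (C1 methyl-bearing, C2, C3, C4 carrying oxygen and isopropyl, C5, C6) the only alkene, C1=C2, lies across the ring from the quaternary C4, so opening it by retro-metathesis leaves the acyclic carbinol 10 with an allyl and a 3-methylbut-3-enyl arm on C4.
- Further cuts: C5–C6 (epoxide plus 2-methylallyl Grignard reagent), C3–C4 (enolate allylation), and on the arene (ring A) the two aryl–CH2 bonds to the prenyl groups (Stille coupling).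
- Forward: hydroxy acid 1 → dioxolanone → allylation → diol → epoxide → dienol 10 → metathesis closes ring B, the only ring that is made (ring A is bought). Arene branch: acetate, twofold prenylation, saponification, silylation, acid chloride. The halves are joined by O-acylation and the phenol is freed with fluoride.
- Stereochemistry: C4 is the only stereocentre. It comes from (R)-2-hydroxy-3-methylbutanoic acid by self-regeneration of the stereocentre (cis acetal, allyl bromide enters trans to tert-butyl), and no later step breaks a bond at C4.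

Key step: step 6

Remark: C4 is taken from the chiral pool because a catalyst-controlled allyl addition to 2,6-dimethylhept-6-en-3-one would have to tell isopropyl from a primary alkyl chain; 1 and 12 are purchased (12 is otherwise one bromination from methyl 4-hydroxybenzoate).

**Route**

Step 1
Reactants: 1 (2R)-2-hydroxy-3-methylbutanoic acid
Product: 2 (2R,5R)-2-tert-butyl-5-(propan-2-yl)-1,3-dioxolan-4-one (cis)
Conditions: t-BuCHO (1.5 equiv), p-TsOH·H2O (cat.), H2SO4 (cat.), pentane, reflux, azeotropic removal of water; crystallisation from pentane at −78 °C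
Reagents that add atoms: pivalaldehyde (2,2-dimethylpropanal), CC(C)(C)C=O
Why: Acid-catalysed acetalisation under equilibrating conditions should favour the cis dioxolanone with tert-butyl and isopropyl on the same ring face (C5 keeps the configuration of 1, C2 is set relative to it by thermodynamic control), and crystallisation removes the trans isomer that would lead into the enantiomeric series.

Step 2
Reactants: 2 (2R,5R)-2-tert-butyl-5-(propan-2-yl)-1,3-dioxolan-4-one; 3 allyl bromide (3-bromoprop-1-ene)
Product: 5 (2R,5R)-2-tert-butyl-5-(propan-2-yl)-5-(prop-2-en-1-yl)-1,3-dioxolan-4-one, via lithium enolate 4 (not isolated)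
Conditions: LiN(i-Pr)2 (1.1 equiv), THF, −78 °C; then 3 (1.5 equiv), −78 to −30 °C; aq. NH4Cl
Reagents that add atoms: none
Why: Enolate alkylation with self-regeneration of the stereocentre: deprotonation flattens C5 while the acetal carbon keeps the stereochemical information, and allyl bromide should enter anti to the tert-butyl group, on the face the hydrogen left, so the quaternary centre forms as 5R with isopropyl and tert-butyl still cis.

Step 3
Reactants: 5 (2R,5R)-2-tert-butyl-5-(propan-2-yl)-5-(prop-2-en-1-yl)-1,3-dioxolan-4-one
Product: 6 (2R)-2-(propan-2-yl)pent-4-ene-1,2-diol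
Conditions: LiAlH4 (1.5 equiv), THF, 0 °C to rt; aq. NaOH work-up
Reagents that add atoms: none
Why: Hydride reduction of the lactone-type carbonyl gives a hemiacetal alkoxide that collapses, so the acetal carbon leaves as pivalaldehyde (reduced on to 2,2-dimethylpropan-1-ol) and the 1,2-diol is released without any bond to the quaternary carbon being broken.

Step 4
Reactants: 6 (2R)-2-(propan-2-yl)pent-4-ene-1,2-diol
Product: 8 (2R)-2-(propan-2-yl)-2-(prop-2-en-1-yl)oxirane, via sodium alkoxide tosylate 7 (not isolated)
Conditions: NaH (2.2 equiv), THF, 0 °C; TsCl (1.0 equiv), 0 °C to rt; the volatile epoxide is kept as a concentrated ethereal solution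
Reagents that add atoms: none
Why: One-pot monosulfonylation and intramolecular Williamson etherification: only the unhindered primary alkoxide should be tosylated, and the neighbouring tertiary alkoxide then displaces tosylate (3-exo-tet) with the C–O bond at the stereocentre intact.

Step 5
Reactants: 8 (2R)-2-(propan-2-yl)-2-(prop-2-en-1-yl)oxirane; 9 (2-methylprop-2-en-1-yl)magnesium chloride
Product: 10 (4R)-7-methyl-4-(propan-2-yl)octa-1,7-dien-4-ol
Conditions: 9 (1.5 equiv, 0.5 M in THF), CuBr·SMe2 (10 mol%), THF, −40 to 0 °C; aq. NH4Cl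
Reagents that add atoms: none
Why: Copper-catalysed SN2 opening of a 2,2-disubstituted epoxide by an allylic Grignard reagent should occur at the unsubstituted ring carbon, which builds the 3-methylbut-3-enyl arm and leaves the configuration of the carbinol carbon untouched.

Step 6
Reactants: 10 (4R)-7-methyl-4-(propan-2-yl)octa-1,7-dien-4-ol
Product: 11 (R)-terpinen-4-ol [(1R)-4-methyl-1-(propan-2-yl)cyclohex-3-en-1-ol]
Conditions: second-generation Grubbs catalyst RuCl2(=CHPh)(PCy3)(H2IMes) (3 mol%), 1,4-benzoquinone (10 mol%), CH2Cl2 (0.02 M), 40 °C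
Reagents that add atoms: none
Why: The ruthenium benzylidene should first exchange with the monosubstituted allyl alkene of 10, and the resulting alkylidene adds intramolecularly across the 1,1-disubstituted alkene to a ruthenacyclobutane whose cycloreversion forms C1=C2 and passes on a ruthenium methylidene that re-enters the cycle with loss of ethene. This is ordinary ring-closing olefin metathesis of a 1,7-diene with one 1,1-disubstituted alkene, the usual access to 1-methylcyclohexenes. Ring B closes as a six-membered carbocycle by formation of its only double bond, the allyl arm supplying C3 and C2 and the 3-methylbut-3-enyl arm supplying C5, C6, C1 and the methyl group. No stereocentre is formed, and C4, at which no bond is broken, keeps the R configuration fixed in step 2. The step needs cyclisation to win over intermolecular metathesis and the new trisubstituted alkene to stay in place; the fully substituted carbinol carbon between the arms (gem-disubstituent effect), the unstrained ring size, dilution and escape of ethene secure the first, and benzoquinone with a short reaction time suppresses ruthenium hydride migration of the alkene. The free tertiary alcohol is tolerated by this catalyst.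

Step 7
Reactants: 12 methyl 3,5-dibromo-4-hydroxybenzoate
Product: 13 methyl 4-acetoxy-3,5-dibromobenzoate
Conditions: Ac2O (1.5 equiv), Et3N (2 equiv), DMAP (5 mol%), CH2Cl2, 0 °C to rt
Reagents that add atoms: acetic anhydride, CC(=O)OC(C)=O
Why: DMAP-catalysed O-acetylation masks the acidic phenol, which would otherwise protonate the allylic stannane in the next step, and makes the aryl bromides more electron-poor for oxidative addition.

Step 8
Reactants: 13 methyl 4-acetoxy-3,5-dibromobenzoate; 14 tributyl(3-methylbut-2-en-1-yl)stannane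
Product: 16 methyl 4-acetoxy-3,5-bis(3-methylbut-2-en-1-yl)benzoate, via monoprenyl bromide 15 (not isolated)
Conditions: 14 (2.6 equiv), Pd(PPh3)4 (8 mol%), degassed DMF, 95 °C; aq. KF work-up
Reagents that add atoms: none
Why: Twofold Stille coupling: zerovalent palladium inserts into each C–Br bond, the prenyl group is transferred from tin, and reductive elimination from the less hindered primary terminus of the allyl ligand should give the linear 3-methylbut-2-enyl groups, with the ester and aryl acetate inert under these neutral conditions.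

Step 9
Reactants: 16 methyl 4-acetoxy-3,5-bis(3-methylbut-2-en-1-yl)benzoate
Product: 18 4-hydroxy-3,5-bis(3-methylbut-2-en-1-yl)benzoic acid, via lithium phenoxide ester 17 (not isolated)
Conditions: LiOH·H2O (5 equiv), THF/MeOH/H2O, rt to 40 °C; then 1 M HCl, 0 °C, to pH 3
Reagents that add atoms: lithium hydroxide, [Li+].[OH-]
Why: Saponification (acyl–oxygen cleavage by hydroxide) removes the aryl acetate first and then the methyl ester, and a cold, brief, mildly acidic work-up avoids acid-induced cyclisation of the ortho-prenyl phenol to a chroman.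

Step 10
Reactants: 18 4-hydroxy-3,5-bis(3-methylbut-2-en-1-yl)benzoic acid
Product: 20 tert-butyldimethylsilyl 4-[(tert-butyldimethylsilyl)oxy]-3,5-bis(3-methylbut-2-en-1-yl)benzoate, via silyl ester phenol 19 (not isolated)
Conditions: TBSCl (2.5 equiv), imidazole (5 equiv), DMF, rt to 40 °C; pentane/cold water partition, used directly
Reagents that add atoms: tert-butyldimethylsilyl chloride, CC(C)(C)[Si](C)(C)Cl
Why: Silylation with TBSCl/imidazole takes the carboxylic acid first and then the hindered phenol, giving a compound whose phenol is protected and whose carboxyl group is already set up for neutral conversion to the acid chloride.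

Step 11
Reactants: 20 tert-butyldimethylsilyl 4-[(tert-butyldimethylsilyl)oxy]-3,5-bis(3-methylbut-2-en-1-yl)benzoate
Product: 21 4-[(tert-butyldimethylsilyl)oxy]-3,5-bis(3-methylbut-2-en-1-yl)benzoyl chloride
Conditions: (COCl)2 (1.2 equiv), DMF (cat.), CH2Cl2, 0 °C to rt; volatiles including TBSCl removed under high vacuum
Reagents that add atoms: oxalyl chloride, O=C(Cl)C(=O)Cl
Why: Silyl esters are converted to acid chlorides by oxalyl chloride and catalytic DMF (chloroiminium activation) with release of TBSCl instead of HCl, so the acid-sensitive prenyl alkenes and the aryl silyl ether should survive.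

Step 12
Reactants: 11 (R)-terpinen-4-ol; 21 4-[(tert-butyldimethylsilyl)oxy]-3,5-bis(3-methylbut-2-en-1-yl)benzoyl chloride
Product: 23 (1R)-4-methyl-1-(propan-2-yl)cyclohex-3-en-1-yl 4-[(tert-butyldimethylsilyl)oxy]-3,5-bis(3-methylbut-2-en-1-yl)benzoate, via lithium alkoxide 22 (not isolated)
Conditions: 11, n-BuLi (1.0 equiv), THF, −78 to 0 °C; then 21 (1.2 equiv), THF, −78 °C to rt
Reagents that add atoms: none
Why: O-Acylation of a preformed lithium tertiary alkoxide by an aroyl chloride (addition–elimination at the acyl carbon) is the standard way to esters of tertiary alcohols; the acid chloride has no α-hydrogen, the di-ortho-substituted aryl silyl ether is shielded from the alkoxide, and the C–O bond at C4 is not broken, so the R configuration is retained.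

Step 13
Reactants: 23 (1R)-4-methyl-1-(propan-2-yl)cyclohex-3-en-1-yl 4-[(tert-butyldimethylsilyl)oxy]-3,5-bis(3-methylbut-2-en-1-yl)benzoate
Product: 24 (1R)-4-methyl-1-(propan-2-yl)cyclohex-3-en-1-yl 4-hydroxy-3,5-bis(3-methylbut-2-en-1-yl)benzoate (the target)
Conditions: TBAF (1.2 equiv), AcOH (1.2 equiv), THF, 0 °C
Reagents that add atoms: none
Why: Fluoride cleaves the aryl silyl ether through the strong Si–F bond while acetic acid buffers the phenoxide, and these non-acidic, non-hydrolytic conditions should leave the tertiary benzoate, the prenyl groups and the ring alkene alone.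

**Compound list**

1 | (2R)-2-hydroxy-3-methylbutanoic acid | CC(C)[C@@H](O)C(=O)O | starting material
2 | (2R,5R)-2-tert-butyl-5-(propan-2-yl)-1,3-dioxolan-4-one (cis) | CC(C)[C@H]1O[C@@H](C(C)(C)C)OC1=O | intermediate
3 | 3-bromoprop-1-ene (allyl bromide) | C=CCBr | starting material
4 | lithium (2R)-2-tert-butyl-5-(propan-2-yl)-1,3-dioxol-4-olate (lithium enolate of 2) | [Li+].CC(C)C1=C([O-])O[C@H](C(C)(C)C)O1 | intermediate
5 | (2R,5R)-2-tert-butyl-5-(propan-2-yl)-5-(prop-2-en-1-yl)-1,3-dioxolan-4-one | CC(C)[C@@]1(CC=C)O[C@@H](C(C)(C)C)OC1=O | intermediate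
6 | (2R)-2-(propan-2-yl)pent-4-ene-1,2-diol | O[C@@](CO)(C(C)C)CC=C | intermediate
7 | sodium (2R)-1-[(4-methylbenzenesulfonyl)oxy]-2-(propan-2-yl)pent-4-en-2-olate | [Na+].[O-][C@@](COS(=O)(=O)c1ccc(C)cc1)(C(C)C)CC=C | intermediate
8 | (2R)-2-(propan-2-yl)-2-(prop-2-en-1-yl)oxirane | CC(C)[C@]1(CC=C)CO1 | intermediate
9 | (2-methylprop-2-en-1-yl)magnesium chloride | C=C(C)C[Mg]Cl | starting material
10 | (4R)-7-methyl-4-(propan-2-yl)octa-1,7-dien-4-ol | O[C@@](CCC(C)=C)(C(C)C)CC=C | intermediate
11 | (R)-terpinen-4-ol, (1R)-4-methyl-1-(propan-2-yl)cyclohex-3-en-1-ol | O[C@@]1(C(C)C)CC=C(C)CC1 | intermediate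
12 | methyl 3,5-dibromo-4-hydroxybenzoate | COC(=O)c1cc(Br)c(O)c(Br)c1 | starting material
13 | methyl 4-acetoxy-3,5-dibromobenzoate | COC(=O)c1cc(Br)c(OC(C)=O)c(Br)c1 | intermediate
14 | tributyl(3-methylbut-2-en-1-yl)stannane | CCCC[Sn](CCCC)(CCCC)CC=C(C)C | starting material
15 | methyl 4-acetoxy-3-bromo-5-(3-methylbut-2-en-1-yl)benzoate | COC(=O)c1cc(Br)c(OC(C)=O)c(CC=C(C)C)c1 | intermediate
16 | methyl 4-acetoxy-3,5-bis(3-methylbut-2-en-1-yl)benzoate | COC(=O)c1cc(CC=C(C)C)c(OC(C)=O)c(CC=C(C)C)c1 | intermediate
17 | lithium 4-(methoxycarbonyl)-2,6-bis(3-methylbut-2-en-1-yl)phenolate | [Li+].COC(=O)c1cc(CC=C(C)C)c([O-])c(CC=C(C)C)c1 | intermediate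
18 | 4-hydroxy-3,5-bis(3-methylbut-2-en-1-yl)benzoic acid | CC(C)=CCc1cc(C(=O)O)cc(CC=C(C)C)c1O | intermediate
19 | tert-butyldimethylsilyl 4-hydroxy-3,5-bis(3-methylbut-2-en-1-yl)benzoate | CC(C)=CCc1cc(C(=O)O[Si](C)(C)C(C)(C)C)cc(CC=C(C)C)c1O | intermediate
20 | tert-butyldimethylsilyl 4-[(tert-butyldimethylsilyl)oxy]-3,5-bis(3-methylbut-2-en-1-yl)benzoate | CC(C)=CCc1cc(C(=O)O[Si](C)(C)C(C)(C)C)cc(CC=C(C)C)c1O[Si](C)(C)C(C)(C)C | intermediate
21 | 4-[(tert-butyldimethylsilyl)oxy]-3,5-bis(3-methylbut-2-en-1-yl)benzoyl chloride | CC(C)=CCc1cc(C(Cl)=O)cc(CC=C(C)C)c1O[Si](C)(C)C(C)(C)C | intermediate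
22 | lithium (1R)-4-methyl-1-(propan-2-yl)cyclohex-3-en-1-olate | [Li+].[O-][C@@]1(C(C)C)CC=C(C)CC1 | intermediate
23 | (1R)-4-methyl-1-(propan-2-yl)cyclohex-3-en-1-yl 4-[(tert-butyldimethylsilyl)oxy]-3,5-bis(3-methylbut-2-en-1-yl)benzoate | CC(C)=CCc1cc(C(=O)O[C@@]2(C(C)C)CC=C(C)CC2)cc(CC=C(C)C)c1O[Si](C)(C)C(C)(C)C | intermediate
24 | (1R)-4-methyl-1-(propan-2-yl)cyclohex-3-en-1-yl 4-hydroxy-3,5-bis(3-methylbut-2-en-1-yl)benzoate (CNP0120997.1) | CC(C)=CCc1cc(C(=O)O[C@@]2(C(C)C)CC=C(C)CC2)cc(CC=C(C)C)c1O | target

**Summary**

Total step count: 13. Longest linear sequence: 8 steps (1 to 24 through steps 1–6, 12 and 13); the arene branch (steps 7–11) joins at step 12.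

Steps most likely to fail:

1. Step 12. Acylation of the hindered tertiary alkoxide may be slow enough for the alkoxide to attack silicon instead (silyl transfer from the aryl ether, or silylation by residual TBSCl), so that conversion stalls. The fallback avoids the alkoxide and acylates neutral 11 with a symmetrical anhydride under magnesium bromide/tertiary amine dual activation, a known way to benzoylate tertiary alcohols. It sets out from 20 and 21 and comes back at 23. The silyl ester of 20 is hydrolysed selectively (AcOH, THF/H2O, 0 °C) to 4-[(tert-butyldimethylsilyl)oxy]-3,5-bis(3-methylbut-2-en-1-yl)benzoic acid F1. F1 and 21 with Et3N in CH2Cl2 give 4-[(tert-butyldimethylsilyl)oxy]-3,5-bis(3-methylbut-2-en-1-yl)benzoic anhydride F2. F2 with 11, MgBr2·OEt2 and i-Pr2NEt in CH2Cl2 at rt should give 23, one equivalent of F1 being recovered.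

2. Step 8. Allylic transposition at palladium (reductive elimination at the tertiary terminus) may give 1,1-dimethylallyl isomers, or the sequence may stall after the first coupling. The fallback removes the regiochemical question by coupling a symmetrical allyl group and installing the gem-dimethyl terminus afterwards. It sets out from 13 and comes back at 16. Twofold Stille coupling of 13 with allyltributylstannane (Pd(PPh3)4, DMF, 95 °C) gives methyl 4-acetoxy-3,5-di(prop-2-en-1-yl)benzoate F3. Cross-metathesis of F3 with 2-methylbut-2-ene (as co-solvent, second-generation Grubbs catalyst, CH2Cl2, 40 °C) should convert both allyl groups into prenyl groups and give 16.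

3. Step 1. Incomplete cis selectivity in the equilibrating acetalisation, or co-crystallisation of the isomers, would carry trans acetal into step 2, where it gives the enantiomer of 5 and lowers the enantiomeric purity of everything downstream. The fallback closes the acetal under kinetic control instead. It sets out from 1 and comes back at 2. Acid 1 is bis-silylated (TMSCl, Et3N, CH2Cl2) to trimethylsilyl (2R)-3-methyl-2-[(trimethylsilyl)oxy]butanoate F4. F4 with pivalaldehyde and catalytic TMSOTf in CH2Cl2 at −78 °C should give 2, since this low-temperature silyl-transfer acetalisation is known to favour the cis dioxolanone strongly.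

**Further compounds**

F1 | step 12 | 4-[(tert-butyldimethylsilyl)oxy]-3,5-bis(3-methylbut-2-en-1-yl)benzoic acid | CC(C)=CCc1cc(C(=O)O)cc(CC=C(C)C)c1O[Si](C)(C)C(C)(C)C
F2 | step 12 | 4-[(tert-butyldimethylsilyl)oxy]-3,5-bis(3-methylbut-2-en-1-yl)benzoic anhydride | CC(C)=CCc1cc(C(=O)OC(=O)c2cc(CC=C(C)C)c(O[Si](C)(C)C(C)(C)C)c(CC=C(C)C)c2)cc(CC=C(C)C)c1O[Si](C)(C)C(C)(C)C
F3 | step 8 | methyl 4-acetoxy-3,5-di(prop-2-en-1-yl)benzoate | COC(=O)c1cc(CC=C)c(OC(C)=O)c(CC=C)c1
F4 | step 1 | trimethylsilyl (2R)-3-methyl-2-[(trimethylsilyl)oxy]butanoate | CC(C)[C@@H](O[Si](C)(C)C)C(=O)O[Si](C)(C)C
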